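## The problem

The target is a C21 furanoterpenoid in which a 3-substituted furan (ring A) and a 3-methyl-4-acyloxyfuran-2(5H)-one (ring B, a tetronic acid palmitate) are joined by a linear thirteen-carbon chain. The chain carries two E-trisubstituted alkenes that map onto (2E,6E)-farnesol, so their geometry can be bought; the tail of the chain and ring B have to be built. The only stereocentre is the S-configured CH(CH3) next to the exocyclic CH. It bears no heteroatom or carbonyl and has no stereogenic neighbour, so a reagent must set it. The exocyclic alkene at C5 of ring B must be 5E (chain syn to C4), which condensation chemistry does not favour, so it has to come from a stereospecific step. The furan is sensitive to acid, electrophilic halogen, oxidants and strong base at C2–H. The enol ester of ring B is sensitive to nucleophiles, and the hydrogen of the stereocentre becomes vinylogously acidic once an ynone, enone or ylidene lactone sits beside it. The feature that opens the route is that the stereocentre is a methine flanked by a methyl group, a chain CH2 and an sp2 carbon. With boron in place of the sp2 carbon it is a secondary boronic ester that can be assembled from a chain CH2–B unit and a CH(CH3) carbenoid, and whose boron can later be exchanged for carbon with retention.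

## Retrosynthesis

**Enol ester.** The acyl C–O bond of the enol ester is cut first, giving tetronic acid 34 and palmitoyl chloride 35. This is the most labile bond of 36 and would not survive fluoride, copper or strong base, so it is made last. The forward step asks only for O-acylation, which is assured because C3 of ring B is blocked by its methyl group.

**Ring B.** In 34 the lactone bond O1–C5 is cut, which leads through cesium carboxylate 33 to the acyclic α-iodo enone β-keto ester 32. Against the neighbouring cut at the exocyclic C=C (condensation of a tetronate with an α-branched aldehyde), this cut turns the 5E problem into the geometry of a vinyl iodide, which copper transfers to oxygen with retention. It also never places the stereocentre α to an aldehyde. The forward reaction must free the carboxylate without water and form the C–O bond before the β-keto carboxylate loses CO2.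

**Iodoalkene and β-keto ester.** The C–I bond of 32 is traced through vinylstannane 31 to ynone 30, because syn-hydrostannation of an ynone puts tin α to the carbonyl and hydrogen on the same face. Adjusting the oxidation level gives alcohol 29, and cutting its carbinol–Cα bond gives ynal 24 and ester 27 (through enolate 28). The alkyne has no geometry to control and the two aldol stereocentres are later erased. The forward steps need α-regiochemistry and syn addition, and must avoid base-induced ynone-to-allenone isomerisation.

**Alkyne from boron.** The C(sp)–C(sp3) bond at the stereocentre of 24 is cut. Ynal 24 comes from acetylide 23 and bromoalkene 22, and 22 from secondary boronic ester 19 through ate complex 20 and iodo boronic ester 21. This Zweifel-type exchange moves the stereocentre from boron to carbon with retention. The alternative, homologating an α-methyl aldehyde, is kept only as a reserve because that aldehyde is configurationally labile. Boronic ester 19 is stable to chromatography and storage.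

**Key disconnection.** In 19 the CH2–CH(CH3) bond is cut, giving primary boronic ester 13 and ethyl carbamate 16, which supplies the methine and its methyl group via lithiated carbamate 17 and ate complex 18. Both partners are carbon nucleophiles; boron accepts one and passes the other on. The competing cut, alkylation of a chiral propanoate enolate with the chain halide, would place the stereocentre next to a carbonyl and need reduction and homologation. Here 13 has no stereocentre at all. The forward step needs a chiral diamine ligand of the correct sense (specified in step 11), a single homologation, and no metalation of the furan.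

**Chain terminus and furan.** The C–B bond of 13 is traced to the C–Cl bond of 11 with diboron 12. The allylic C–C bond of 11 is cut to allylic acetate 7 and chloride 9 (as Grignard reagent 10). A primary chloride is chosen because it is inert while the copper-catalysed allylic coupling runs and can then be borylated directly, so the hydroxyl needs no protecting group. The furan enters only after all electrophilic and oxidative operations.

**Farnesol degradation.** Chloride 7 comes from alcohol 6, aldehyde 5, epoxide 4, bromohydrin 3, acetate 2 and farnesol 1. The terminal isopropylidene unit is excised as acetone, and both E-alkenes come unchanged from 1. The acetate of 2 protects the alcohol, deactivates the 2,3-alkene toward bromonium formation, and later serves as the allylic leaving group.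

**Small components.** Carbamate 16 is made from ethanol 14 and carbamoyl chloride 15, ester 27 from propanoyl chloride 25 and silyl alcohol 26, and chloride 9 from furan-3-ylmethanol 8.

## Roads not taken

**Alternative 1:** Copper-mediated enol lactone closure as the governing idea. The cut is O1–C5 of ring B. In the forward direction the fluoride-labile ester A2 is unmasked to its carboxylate and a phenanthroline-ligated copper iodide catalyst joins oxygen to the iodine-bearing vinyl carbon, giving tetronic acid A1.
- Merits: ring B and the 5E geometry arise in one stereospecific step from an acyclic precursor, and the tetronic acid needs no protecting group.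
- Weak points: the idea says nothing about the S centre. A2 must still come from an enantioenriched ynal such as 24, and the usual sources (auxiliary alkylation, reduction, one-carbon homologation) pass through a configurationally labile α-methyl aldehyde. The β-keto carboxylate may also decarboxylate.
- Comparison: for the ring closure the two plans are equal, since A1 is compound 34 and A2 is compound 32, and the chosen route uses this closure as step 18 and inherits its risk. The chosen plan adds a defined origin for the stereocentre as a C–B bond that never sits α to a carbonyl.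

**Alternative 2:** Stereoretentive Negishi coupling onto a preformed ring B. The cut is the bond between the exocyclic CH and the stereocentre. Secondary iodide A5 is converted by iodine–lithium exchange and transmetalation into mixed dialkylzinc A6, which couples under palladium catalysis with (E)-iodomethylidene tetronate A4 to give protected tetronate A3.
- Merits: this is the most convergent plan. Ring B and its E geometry are secured in a small fragment before the chain is committed, and only deprotection to 34 and acylation follow. After the stereocentre is set it is clearly shorter than the chosen route, which needs seven further operations.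
- Weak points: the unstabilised secondary alkyllithium from A5 keeps its configuration only at very low temperature. The alkyllithium used for exchange meets the acidic C2–H of the furan. A5 must itself be made enantiopure by substitution at a secondary carbinol and can racemise by iodide exchange. β-Hydride elimination and reinsertion at palladium would give the linear isomer.
- Comparison: the chosen plan gives up convergence and pays with a longer endgame. In return every carrier of the stereocentre (19, 22, 24) is configurationally stable at room temperature, and each transfer is a stereospecific 1,2-migration.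

**Alternative 3:** Ene-reductase reduction of a 2-methyl-2-enal. No skeletal bond is cut. An Old Yellow Enzyme-type reductase with recycled nicotinamide cofactor adds hydride to C3 and a proton to C2 of enal A8, giving (S)-aldehyde A7.
- Merits: the asymmetric step is catalytic, aqueous and needs neither a stoichiometric chiral amine nor cryogenics. The front end is shorter, because A8 keeps all fifteen farnesyl carbons. Acetate 2 and Grignard reagent 10 would give hydrocarbon A9, and terminal allylic oxidation would give A8, with no excision of three carbons and re-addition of two. In step economy before the stereocentre this road is better.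
- Weak points: A7 has an acidic α-hydrogen and is exposed to buffered water, so its optical purity depends on how quickly it is removed. The lipophilic C20 substrate needs cosolvent and the facial preference of the enzyme would have to be screened. Allylic oxidation of A9 must distinguish three trisubstituted alkenes beside a furan. A7 must still be converted to 24 by dibromo-olefination, so the labile aldehyde is handled twice.
- Comparison: the chosen plan spends about four more steps on degradation of 1. Against that it forms the stereocentre as a non-epimerisable C–B bond with reagent control of predictable sense.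

Key step: step 11

Remark on the chemistry: s-BuLi with (−)-sparteine removes the pro-S hydrogen of O-alkyl carbamates, so the S boronic ester 19 requires (+)-sparteine (or the (+)-sparteine surrogate diamine), which is assumed to be available. The centres at C10 of 3 and 4 and at C2/C3 of 29–33 are uncontrolled and are all excised or become sp2 later.

## Route

Step 1
Reactants: 1 (2E,6E)-farnesol
Product: 2 (2E,6E)-3,7,11-trimethyldodeca-2,6,10-trien-1-yl acetate
Conditions: Ac2O, pyridine, DMAP (cat.), CH2Cl2, rt
Reagents that add atoms: acetic anhydride, CC(=O)OC(C)=O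
Why: Standard DMAP-catalysed acetylation of a primary allylic alcohol; the acetate later deactivates the 2,3-alkene and serves as the allylic leaving group.

Step 2
Reactants: 2 (2E,6E)-3,7,11-trimethyldodeca-2,6,10-trien-1-yl acetate
Product: 3 (2E,6E)-10-bromo-11-hydroxy-3,7,11-trimethyldodeca-2,6-dien-1-yl acetate (racemic)
Conditions: NBS, THF/H2O, 0 °C
Reagents that add atoms: N-bromosuccinimide, BrN1C(=O)CCC1=O; water, O
Why: Bromohydrin formation in aqueous THF should select the terminal isopropylidene alkene, the most electron-rich and most exposed one, with water opening the bromonium ion at the tertiary carbon. The new CHBr centre is racemic and is excised in step 4.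

Step 3
Reactants: 3 (2E,6E)-10-bromo-11-hydroxy-3,7,11-trimethyldodeca-2,6-dien-1-yl acetate
Product: 4 (2E,6E)-9-(3,3-dimethyloxiran-2-yl)-3,7-dimethylnona-2,6-dien-1-yl acetate (racemic)
Conditions: DBU, CH2Cl2, rt
Reagents that add atoms: none
Why: Intramolecular Williamson etherification (3-exo-tet) of the bromohydrin; an amidine base in an aprotic solvent spares the acetate that carbonate in methanol would cleave.

Step 4
Reactants: 4 (2E,6E)-9-(3,3-dimethyloxiran-2-yl)-3,7-dimethylnona-2,6-dien-1-yl acetate
Product: 5 (2E,6E)-3,7-dimethyl-10-oxodeca-2,6-dien-1-yl acetate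
Conditions: HIO4·2H2O, THF/Et2O, 0 °C
Reagents that add atoms: none
Why: Periodic acid should open the trisubstituted epoxide to the diol and cleave it in the same flask (Malaprade-type glycol cleavage), releasing acetone; the acetate and the two remaining alkenes are inert to periodate.

Step 5
Reactants: 5 (2E,6E)-3,7-dimethyl-10-oxodeca-2,6-dien-1-yl acetate
Product: 6 (2E,6E)-10-hydroxy-3,7-dimethyldeca-2,6-dien-1-yl acetate
Conditions: NaBH4, MeOH, 0 °C
Reagents that add atoms: none
Why: Chemoselective borohydride reduction of an aldehyde beside an ester.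

Step 6
Reactants: 6 (2E,6E)-10-hydroxy-3,7-dimethyldeca-2,6-dien-1-yl acetate
Product: 7 (2E,6E)-10-chloro-3,7-dimethyldeca-2,6-dien-1-yl acetate
Conditions: PPh3, NCS, CH2Cl2, 0 °C → rt
Reagents that add atoms: N-chlorosuccinimide, ClN1C(=O)CCC1=O
Why: Appel-type chlorination through the alkoxyphosphonium salt, an SN2 displacement at a primary carbon; the allylic acetate and the alkenes are not touched.

Step 7
Reactants: 8 furan-3-ylmethanol
Product: 9 3-(chloromethyl)furan
Conditions: SOCl2, pyridine, Et2O, 0 °C
Reagents that add atoms: thionyl chloride, ClS(Cl)=O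
Why: Chlorination of a primary furylmethyl alcohol via its chlorosulfite; pyridine takes up HCl so the furan is not exposed to acid, and 9 is used promptly.

Step 8
Reactants: 7 (2E,6E)-10-chloro-3,7-dimethyldeca-2,6-dien-1-yl acetate; 9 3-(chloromethyl)furan
Product: 11 3-[(3E,7E)-11-chloro-4,8-dimethylundeca-3,7-dien-1-yl]furan, via (furan-3-ylmethyl)magnesium chloride 10 (not isolated)
Conditions: 9, Mg, THF, 0 °C → rt; then 7, Li2CuCl4 (5 mol %), THF, −20 → 0 °C
Reagents that add atoms: none
Why: Copper-catalysed allylic substitution of a primary allylic acetate by a Grignard reagent; attack at the unhindered α-carbon is expected because γ-attack would build a quaternary centre, and the E geometry is retained. The primary alkyl chloride does not couple at this temperature.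

Step 9
Reactants: 11 3-[(3E,7E)-11-chloro-4,8-dimethylundeca-3,7-dien-1-yl]furan; 12 bis(pinacolato)diboron
Product: 13 2-[(4E,8E)-11-(furan-3-yl)-4,8-dimethylundeca-4,8-dien-1-yl]-4,4,5,5-tetramethyl-1,3,2-dioxaborolane
Conditions: CuCl (5 mol %), Xantphos (5 mol %), KOt-Bu, THF, rt
Reagents that add atoms: none
Why: Copper-catalysed boryl substitution of a primary alkyl halide: alkoxide and 12 generate a boryl complex of monovalent copper that replaces chloride. Trisubstituted alkenes and the furan are not borylated without a proton source.

Step 10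
Reactants: 14 ethanol; 15 N,N-diisopropylcarbamoyl chloride
Product: 16 ethyl N,N-diisopropylcarbamate
Conditions: Et3N, CH2Cl2, reflux
Reagents that add atoms: none
Why: Carbamoylation of a primary alcohol by nucleophilic acyl substitution.

Step 11
Reactants: 13 2-[(4E,8E)-11-(furan-3-yl)-4,8-dimethylundeca-4,8-dien-1-yl]-4,4,5,5-tetramethyl-1,3,2-dioxaborolane; 16 ethyl N,N-diisopropylcarbamate
Product: 19 2-[(2S,6E,10E)-13-(furan-3-yl)-6,10-dimethyltrideca-6,10-dien-2-yl]-4,4,5,5-tetramethyl-1,3,2-dioxaborolane, via (R)-1-lithioethyl N,N-diisopropylcarbamate sparteine complex 17 (not isolated), via lithium boronate complex 18 (not isolated)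
Conditions: 16, (+)-sparteine, s-BuLi, Et2O, −78 °C, 5 h; then 13, −78 °C, 1 h; then reflux (35 °C), 16 h
Reagents that add atoms: none
Why: s-BuLi bound to (+)-sparteine removes the pro-R hydrogen of 16 and gives the chelated, configurationally stable α-lithio carbamate 17. Boronic ester 13 is added to preformed 17 and boron captures the carbanion with retention, giving ate complex 18. On warming, the chain CH2 shifts from boron to carbon antiperiplanar to the departing carbamate (1,2-metallate rearrangement with inversion at the carbenoid carbon), forming the CH2–CH(CH3) bond. The closest known reaction type is the lithiation–borylation homologation of primary pinacol boronic esters with sparteine-ligated lithiated alkyl carbamates. No ring is closed. The S stereocentre is set by the ligand enantiomer alone, since both the retention at boron capture and the inversion at migration are stereospecific; (−)-sparteine would give the R ester. The step needs a single homologation and no furan metalation: 17 is fully formed before 13 is added so no free s-BuLi meets the furan C2–H, only a small excess of 17 is used, and secondary ester 19 is more hindered than 13. The remote trisubstituted alkenes are inert.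

Step 12
Reactants: 19 2-[(2S,6E,10E)-13-(furan-3-yl)-6,10-dimethyltrideca-6,10-dien-2-yl]-4,4,5,5-tetramethyl-1,3,2-dioxaborolane
Product: 22 3-[(3E,7E,12S)-13-bromo-4,8,12-trimethyltetradeca-3,7,13-trien-1-yl]furan, via lithium 1-bromoethenyl boronate complex 20 (not isolated), via β-iodo boronic ester 21 (not isolated)
Conditions: vinyl bromide, LiN(i-Pr)2, THF, −78 °C; then I2, MeOH, −78 °C; then NaOMe, MeOH, −78 °C → rt; Na2S2O3 quench
Reagents that add atoms: vinyl bromide, C=CBr
Why: Zweifel-type olefination: 1-bromovinyllithium generated beside 19 is trapped as boronate 20, iodine triggers 1,2-migration of the secondary alkyl group with retention at the migrating carbon, and methoxide-induced anti-elimination of boron and iodide from 21 gives the 2-bromoalkene. The stereocentre is transferred, not created.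

Step 13
Reactants: 22 3-[(3E,7E,12S)-13-bromo-4,8,12-trimethyltetradeca-3,7,13-trien-1-yl]furan
Product: 24 (4S,8E,12E)-15-(furan-3-yl)-4,8,12-trimethylpentadeca-8,12-dien-2-ynal, via lithium acetylide 23 (not isolated)
Conditions: LiN(i-Pr)2 (2.3 equiv), THF, −78 → −20 °C; then DMF, −78 °C → rt; inverse quench into aq KH2PO4
Reagents that add atoms: N,N-dimethylformamide, CN(C)C=O
Why: Amide-base 1,2-elimination of HBr from the 2-bromo-1-alkene gives the terminal alkyne, which the second equivalent of base converts to acetylide 23; formylation with DMF then gives the ynal. The vinylic hydrogens are more acidic than the allylic methine, so the allene pathway that would erase the stereocentre is not expected, and the buffered inverse quench keeps liberated dimethylamine from adding to the ynal.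

Step 14
Reactants: 25 propanoyl chloride; 26 2-(trimethylsilyl)ethanol
Product: 27 2-(trimethylsilyl)ethyl propanoate
Conditions: pyridine, CH2Cl2, 0 °C → rt
Reagents that add atoms: none
Why: Esterification of an acid chloride with a primary alcohol.

Step 15
Reactants: 24 (4S,8E,12E)-15-(furan-3-yl)-4,8,12-trimethylpentadeca-8,12-dien-2-ynal; 27 2-(trimethylsilyl)ethyl propanoate
Product: 29 2-(trimethylsilyl)ethyl (6S,10E,14E)-17-(furan-3-yl)-3-hydroxy-2,6,10,14-tetramethylheptadeca-10,14-dien-4-ynoate (mixture at C2 and C3), via lithium ester enolate 28 (not isolated)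
Conditions: 27, LiN(i-Pr)2, THF, −78 °C; then 24, −78 °C; aq NH4Cl
Reagents that add atoms: none
Why: Lithium enolate aldol addition, 1,2 to the ynal at −78 °C; the two new centres form unselectively, and C3 is later oxidised while C2 becomes sp2 in ring B.

Step 16
Reactants: 29 2-(trimethylsilyl)ethyl (6S,10E,14E)-17-(furan-3-yl)-3-hydroxy-2,6,10,14-tetramethylheptadeca-10,14-dien-4-ynoate
Product: 30 2-(trimethylsilyl)ethyl (6S,10E,14E)-17-(furan-3-yl)-2,6,10,14-tetramethyl-3-oxoheptadeca-10,14-dien-4-ynoate
Conditions: Dess–Martin periodinane, NaHCO3, CH2Cl2, 0 °C → rt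
Reagents that add atoms: none
Why: Dess–Martin oxidation of a propargylic secondary alcohol to the ynone under bicarbonate buffer; no strong base is present that could isomerise the ynone to an allenone through the propargylic stereocentre.

Step 17
Reactants: 30 2-(trimethylsilyl)ethyl (6S,10E,14E)-17-(furan-3-yl)-2,6,10,14-tetramethyl-3-oxoheptadeca-10,14-dien-4-ynoate
Product: 32 2-(trimethylsilyl)ethyl (4E,6S,10E,14E)-17-(furan-3-yl)-4-iodo-2,6,10,14-tetramethyl-3-oxoheptadeca-4,10,14-trienoate, via α-stannyl enone 31 (not isolated)
Conditions: Bu3SnH (slow addition), Pd(PPh3)4 (3 mol %), THF, 0 °C; then I2, CH2Cl2, 0 °C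
Reagents that add atoms: iodine, II
Why: Palladium-catalysed syn-hydrostannation of an ynone (oxidative addition of Sn–H to zerovalent palladium, then hydropalladation) places tin α to the carbonyl and hydrogen on the same face at the β-carbon. Iododestannylation proceeds with retention, so iodine ends trans to the stereocentre-bearing carbon (4E).

Step 18
Reactants: 32 2-(trimethylsilyl)ethyl (4E,6S,10E,14E)-17-(furan-3-yl)-4-iodo-2,6,10,14-tetramethyl-3-oxoheptadeca-4,10,14-trienoate
Product: 34 (5E)-5-[(2S,6E,10E)-13-(furan-3-yl)-2,6,10-trimethyltrideca-6,10-dien-1-ylidene]-4-hydroxy-3-methylfuran-2(5H)-one, via cesium β-keto carboxylate 33 (not isolated)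
Conditions: CsF (3 equiv), CuI (20 mol %), 1,10-phenanthroline (40 mol %), DMF, rt → 50 °C; aq citric acid work-up
Reagents that add atoms: none
Why: Fluoride fragments the 2-(trimethylsilyl)ethyl ester to carboxylate 33 without water, acid or hydroxide. Ullmann-type intramolecular O-vinylation by monovalent copper then closes the five-membered lactone (5-exo) with retention of alkene geometry, giving the 5E tetronic acid; the acidic 1,3-dicarbonyl is deprotonated first, which protects the allylic stereocentre from base.

Step 19
Reactants: 34 (5E)-5-[(2S,6E,10E)-13-(furan-3-yl)-2,6,10-trimethyltrideca-6,10-dien-1-ylidene]-4-hydroxy-3-methylfuran-2(5H)-one; 35 palmitoyl chloride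
Product: 36 (2E)-2-[(2S,6E,10E)-13-(furan-3-yl)-2,6,10-trimethyltrideca-6,10-dien-1-ylidene]-4-methyl-5-oxo-2,5-dihydrofuran-3-yl hexadecanoate
Conditions: Et3N, CH2Cl2, 0 °C
Reagents that add atoms: none
Why: O-acylation of a tetronic acid with an acid chloride and amine base; C3 is fully substituted, so only the enol oxygen can be acylated and no C-acyl product can form.

## Compound list

1 | (2E,6E)-3,7,11-trimethyldodeca-2,6,10-trien-1-ol ((2E,6E)-farnesol) | CC(C)=CCC/C(C)=C/CC/C(C)=C/CO | starting material
2 | (2E,6E)-3,7,11-trimethyldodeca-2,6,10-trien-1-yl acetate | CC(C)=CCC/C(C)=C/CC/C(C)=C/COC(C)=O | intermediate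
3 | (2E,6E)-10-bromo-11-hydroxy-3,7,11-trimethyldodeca-2,6-dien-1-yl acetate (racemic) | CC(C)(O)C(Br)CC/C(C)=C/CC/C(C)=C/COC(C)=O | intermediate
4 | (2E,6E)-9-(3,3-dimethyloxiran-2-yl)-3,7-dimethylnona-2,6-dien-1-yl acetate (racemic) | CC1(C)OC1CC/C(C)=C/CC/C(C)=C/COC(C)=O | intermediate
5 | (2E,6E)-3,7-dimethyl-10-oxodeca-2,6-dien-1-yl acetate | O=CCC/C(C)=C/CC/C(C)=C/COC(C)=O | intermediate
6 | (2E,6E)-10-hydroxy-3,7-dimethyldeca-2,6-dien-1-yl acetate | OCCC/C(C)=C/CC/C(C)=C/COC(C)=O | intermediate
7 | (2E,6E)-10-chloro-3,7-dimethyldeca-2,6-dien-1-yl acetate | ClCCC/C(C)=C/CC/C(C)=C/COC(C)=O | intermediate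
8 | furan-3-ylmethanol | OCc1ccoc1 | starting material
9 | 3-(chloromethyl)furan | ClCc1ccoc1 | intermediate
10 | (furan-3-ylmethyl)magnesium chloride (not isolated) | Cl[Mg]Cc1ccoc1 | intermediate
11 | 3-[(3E,7E)-11-chloro-4,8-dimethylundeca-3,7-dien-1-yl]furan | ClCCC/C(C)=C/CC/C(C)=C/CCc1ccoc1 | intermediate
12 | bis(pinacolato)diboron | CC1(C)OB(OC1(C)C)B1OC(C)(C)C(C)(C)O1 | starting material
13 | 2-[(4E,8E)-11-(furan-3-yl)-4,8-dimethylundeca-4,8-dien-1-yl]-4,4,5,5-tetramethyl-1,3,2-dioxaborolane | CC1(C)OB(OC1(C)C)CCC/C(C)=C/CC/C(C)=C/CCc1ccoc1 | intermediate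
14 | ethanol | CCO | starting material
15 | N,N-diisopropylcarbamoyl chloride | ClC(=O)N(C(C)C)C(C)C | starting material
16 | ethyl N,N-diisopropylcarbamate | CCOC(=O)N(C(C)C)C(C)C | intermediate
17 | (R)-1-lithioethyl N,N-diisopropylcarbamate, as its (+)-sparteine complex (not isolated; ligand not drawn) | C[C@@H]([Li])OC(=O)N(C(C)C)C(C)C | intermediate
18 | lithium [(1R)-1-(N,N-diisopropylcarbamoyloxy)ethyl][(4E,8E)-11-(furan-3-yl)-4,8-dimethylundeca-4,8-dien-1-yl](pinacolato)borate (not isolated) | [Li+].C[C@H](OC(=O)N(C(C)C)C(C)C)[B-]1(CCC/C(C)=C/CC/C(C)=C/CCc2ccoc2)OC(C)(C)C(C)(C)O1 | intermediate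
19 | 2-[(2S,6E,10E)-13-(furan-3-yl)-6,10-dimethyltrideca-6,10-dien-2-yl]-4,4,5,5-tetramethyl-1,3,2-dioxaborolane | CC1(C)OB(OC1(C)C)[C@@H](C)CCC/C(C)=C/CC/C(C)=C/CCc1ccoc1 | intermediate
20 | lithium (1-bromoethenyl)[(2S,6E,10E)-13-(furan-3-yl)-6,10-dimethyltrideca-6,10-dien-2-yl](pinacolato)borate (not isolated) | [Li+].C=C(Br)[B-]1(OC(C)(C)C(C)(C)O1)[C@@H](C)CCC/C(C)=C/CC/C(C)=C/CCc1ccoc1 | intermediate
21 | 2-[(3S,7E,11E)-2-bromo-14-(furan-3-yl)-1-iodo-3,7,11-trimethyltetradeca-7,11-dien-2-yl]-4,4,5,5-tetramethyl-1,3,2-dioxaborolane (mixture at C2; not isolated) | ICC(Br)(B1OC(C)(C)C(C)(C)O1)[C@@H](C)CCC/C(C)=C/CC/C(C)=C/CCc1ccoc1 | intermediate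
22 | 3-[(3E,7E,12S)-13-bromo-4,8,12-trimethyltetradeca-3,7,13-trien-1-yl]furan | C=C(Br)[C@@H](C)CCC/C(C)=C/CC/C(C)=C/CCc1ccoc1 | intermediate
23 | lithium (3S,7E,11E)-14-(furan-3-yl)-3,7,11-trimethyltetradeca-7,11-dien-1-yn-1-ide (not isolated) | [Li]C#C[C@@H](C)CCC/C(C)=C/CC/C(C)=C/CCc1ccoc1 | intermediate
24 | (4S,8E,12E)-15-(furan-3-yl)-4,8,12-trimethylpentadeca-8,12-dien-2-ynal | O=CC#C[C@@H](C)CCC/C(C)=C/CC/C(C)=C/CCc1ccoc1 | intermediate
25 | propanoyl chloride | CCC(=O)Cl | starting material
26 | 2-(trimethylsilyl)ethanol | C[Si](C)(C)CCO | starting material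
27 | 2-(trimethylsilyl)ethyl propanoate | CCC(=O)OCC[Si](C)(C)C | intermediate
28 | lithium 1-[2-(trimethylsilyl)ethoxy]prop-1-en-1-olate (enolate geometry immaterial; not isolated) | CC=C(O[Li])OCC[Si](C)(C)C | intermediate
29 | 2-(trimethylsilyl)ethyl (6S,10E,14E)-17-(furan-3-yl)-3-hydroxy-2,6,10,14-tetramethylheptadeca-10,14-dien-4-ynoate (mixture at C2 and C3) | C[Si](C)(C)CCOC(=O)C(C)C(O)C#C[C@@H](C)CCC/C(C)=C/CC/C(C)=C/CCc1ccoc1 | intermediate
30 | 2-(trimethylsilyl)ethyl (6S,10E,14E)-17-(furan-3-yl)-2,6,10,14-tetramethyl-3-oxoheptadeca-10,14-dien-4-ynoate (mixture at C2) | C[Si](C)(C)CCOC(=O)C(C)C(=O)C#C[C@@H](C)CCC/C(C)=C/CC/C(C)=C/CCc1ccoc1 | intermediate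
31 | 2-(trimethylsilyl)ethyl (4E,6S,10E,14E)-17-(furan-3-yl)-2,6,10,14-tetramethyl-3-oxo-4-(tributylstannyl)heptadeca-4,10,14-trienoate (not isolated) | C[Si](C)(C)CCOC(=O)C(C)C(=O)/C(=C\[C@@H](C)CCC/C(C)=C/CC/C(C)=C/CCc1ccoc1)[Sn](CCCC)(CCCC)CCCC | intermediate
32 | 2-(trimethylsilyl)ethyl (4E,6S,10E,14E)-17-(furan-3-yl)-4-iodo-2,6,10,14-tetramethyl-3-oxoheptadeca-4,10,14-trienoate (mixture at C2) | C[Si](C)(C)CCOC(=O)C(C)C(=O)/C(I)=C\[C@@H](C)CCC/C(C)=C/CC/C(C)=C/CCc1ccoc1 | intermediate
33 | cesium (4E,6S,10E,14E)-17-(furan-3-yl)-4-iodo-2,6,10,14-tetramethyl-3-oxoheptadeca-4,10,14-trienoate (not isolated) | [Cs+].[O-]C(=O)C(C)C(=O)/C(I)=C\[C@@H](C)CCC/C(C)=C/CC/C(C)=C/CCc1ccoc1 | intermediate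
34 | (5E)-5-[(2S,6E,10E)-13-(furan-3-yl)-2,6,10-trimethyltrideca-6,10-dien-1-ylidene]-4-hydroxy-3-methylfuran-2(5H)-one | OC1=C(C)C(=O)O/C1=C/[C@@H](C)CCC/C(C)=C/CC/C(C)=C/CCc1ccoc1 | intermediate
35 | palmitoyl chloride (hexadecanoyl chloride) | CCCCCCCCCCCCCCCC(=O)Cl | starting material
36 | (2E)-2-[(2S,6E,10E)-13-(furan-3-yl)-2,6,10-trimethyltrideca-6,10-dien-1-ylidene]-4-methyl-5-oxo-2,5-dihydrofuran-3-yl hexadecanoate | CCCCCCCCCCCCCCCC(=O)OC1=C(C)C(=O)O/C1=C/[C@@H](C)CCC/C(C)=C/CC/C(C)=C/CCc1ccoc1 | target

## Step count and uncertain steps

Total: 19 steps. Longest linear sequence: 16 steps (1, 2, 3, 4, 5, 6, 8, 9, 11, 12, 13, 15, 16, 17, 18, 19, from farnesol 1).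

**Step 11 (key step).** The most likely failure is slow 1,2-migration of the pinacol ate complex with a carbamate leaving group. While the migration lags, the complex can revert to its components and the lithiated carbamate decomposes or loses configuration, lowering conversion and enantiopurity. A second insertion into 19 is a lesser concern.
Fallback: replace the in-flask asymmetric deprotonation by a pre-made, optically purified carbenoid precursor with a better leaving group. Ethanol 14 is esterified with 2,4,6-triisopropylbenzoyl chloride to ethyl 2,4,6-triisopropylbenzoate F1. Lithiation with s-BuLi and (+)-sparteine and stannylation with Me3SnCl give (R)-1-(trimethylstannyl)ethyl 2,4,6-triisopropylbenzoate F2, which can be crystallised. Tin–lithium exchange with n-BuLi at −78 °C gives (R)-1-lithioethyl 2,4,6-triisopropylbenzoate F3 with retention. Addition of 13 gives the lithium boronate complex F4, whose hindered benzoate leaves on warming to room temperature. The sequence sets out from 13 and returns to the route at 19.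

**Step 18.** The most likely failure is loss of CO2 from the β-keto carboxylate before the C–O bond forms, since the coupling needs warming. Base-mediated equilibration of the alkene through an extended enolate is the second concern.
Fallback: close the ring at the alcohol oxidation level, where no β-keto acid exists. From 32, Luche reduction (NaBH4, CeCl3·7H2O, MeOH) gives 2-(trimethylsilyl)ethyl (4E,6S,10E,14E)-17-(furan-3-yl)-3-hydroxy-4-iodo-2,6,10,14-tetramethylheptadeca-4,10,14-trienoate F5. Tetrabutylammonium fluoride frees the stable acid (4E,6S,10E,14E)-17-(furan-3-yl)-3-hydroxy-4-iodo-2,6,10,14-tetramethylheptadeca-4,10,14-trienoic acid F6. Copper-catalysed intramolecular O-vinylation (CuI, trans-N,N′-dimethylcyclohexane-1,2-diamine, Cs2CO3) gives (5E)-5-[(2S,6E,10E)-13-(furan-3-yl)-2,6,10-trimethyltrideca-6,10-dien-1-ylidene]-4-hydroxy-3-methyloxolan-2-one F7. Dess–Martin oxidation of its allylic alcohol returns to the route at 34.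

**Step 13.** The risks are removal of the allylic methine hydrogen instead of a vinylic one (allene formation, which erases the stereocentre), metalation of furan C2 by excess amide followed by ring formylation, and conjugate addition of dimethylamine during the quench.
Fallback: separate elimination from formylation and use no amide base. From 22, fluoride-promoted E2 elimination (tetrabutylammonium fluoride trihydrate, DMF) gives the neutral alkyne 3-[(3E,7E,12S)-4,8,12-trimethyltetradeca-3,7-dien-13-yn-1-yl]furan F8, which is isolated. It is deprotonated with one equivalent of n-BuLi at −78 °C and formylated with DMF, returning at 24.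

**Step 12.** The risk is decomposition of the 1-bromovinyllithium carbenoid before the hindered secondary boronic ester captures it, leaving 19 unchanged. Electrophilic attack of iodine on the furan or the trisubstituted alkenes is the second risk.
Fallback: build the alkyne carbons one at a time. From 19, Matteson homologation with dichloromethyllithium (ZnCl2 promotion) gives 2-[(2S,6E,10E)-1-chloro-13-(furan-3-yl)-2,6,10-trimethyltrideca-6,10-dien-1-yl]-4,4,5,5-tetramethyl-1,3,2-dioxaborolane F9. Buffered peroxide oxidation gives (2S,6E,10E)-13-(furan-3-yl)-2,6,10-trimethyltrideca-6,10-dienal F10 (the compound labelled A7 above), which is used at once. Corey–Fuchs dibromo-olefination (CBr4, PPh3) gives 3-[(3E,7E,12S)-14,14-dibromo-4,8,12-trimethyltetradeca-3,7,13-trien-1-yl]furan F11, and n-BuLi followed by DMF returns at 24. This detour also bypasses step 13.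

**Step 8.** The risks are attack at the γ-carbon (SN2′), attack at the acetate carbonyl, and Wurtz-type self-coupling of the furylmethyl Grignard reagent.
Fallback: change the electrophile from an ester to an allylic halide, the class for which clean α-coupling of this Grignard reagent is best documented. From 7, methanolysis (K2CO3, MeOH) gives (2E,6E)-10-chloro-3,7-dimethyldeca-2,6-dien-1-ol F12. Methanesulfonyl chloride, LiCl and collidine in DMF give (2E,6E)-1,10-dichloro-3,7-dimethyldeca-2,6-diene F13. Its allylic chloride alone couples with 10 under Li2CuCl4 catalysis, returning at 11.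

**Step 9.** The risk is slow activation of the C–Cl bond by the boryl copper species, so that decomposition of the diboron reagent by alkoxide takes over.
Fallback: a polar borylation with no copper. From 11, magnesium insertion (Mg, THF, reflux, 1,2-dibromoethane activation) gives chloro[(4E,8E)-11-(furan-3-yl)-4,8-dimethylundeca-4,8-dien-1-yl]magnesium F14. Trapping with 2-isopropoxy-4,4,5,5-tetramethyl-1,3,2-dioxaborolane at −78 °C returns at 13.

## Further compounds

F1 | step 11 | ethyl 2,4,6-triisopropylbenzoate | CCOC(=O)c1c(C(C)C)cc(C(C)C)cc1C(C)C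
F2 | step 11 | (R)-1-(trimethylstannyl)ethyl 2,4,6-triisopropylbenzoate | C[C@@H]([Sn](C)(C)C)OC(=O)c1c(C(C)C)cc(C(C)C)cc1C(C)C
F3 | step 11 | (R)-1-lithioethyl 2,4,6-triisopropylbenzoate | C[C@@H]([Li])OC(=O)c1c(C(C)C)cc(C(C)C)cc1C(C)C
F4 | step 11 | lithium [(1R)-1-(2,4,6-triisopropylbenzoyloxy)ethyl][(4E,8E)-11-(furan-3-yl)-4,8-dimethylundeca-4,8-dien-1-yl](pinacolato)borate | [Li+].C[C@H](OC(=O)c1c(C(C)C)cc(C(C)C)cc1C(C)C)[B-]1(CCC/C(C)=C/CC/C(C)=C/CCc2ccoc2)OC(C)(C)C(C)(C)O1
F5 | step 18 | 2-(trimethylsilyl)ethyl (4E,6S,10E,14E)-17-(furan-3-yl)-3-hydroxy-4-iodo-2,6,10,14-tetramethylheptadeca-4,10,14-trienoate | C[Si](C)(C)CCOC(=O)C(C)C(O)/C(I)=C\[C@@H](C)CCC/C(C)=C/CC/C(C)=C/CCc1ccoc1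
F6 | step 18 | (4E,6S,10E,14E)-17-(furan-3-yl)-3-hydroxy-4-iodo-2,6,10,14-tetramethylheptadeca-4,10,14-trienoic acid | OC(=O)C(C)C(O)/C(I)=C\[C@@H](C)CCC/C(C)=C/CC/C(C)=C/CCc1ccoc1
F7 | step 18 | (5E)-5-[(2S,6E,10E)-13-(furan-3-yl)-2,6,10-trimethyltrideca-6,10-dien-1-ylidene]-4-hydroxy-3-methyloxolan-2-one | OC1C(C)C(=O)O/C1=C/[C@@H](C)CCC/C(C)=C/CC/C(C)=C/CCc1ccoc1
F8 | step 13 | 3-[(3E,7E,12S)-4,8,12-trimethyltetradeca-3,7-dien-13-yn-1-yl]furan | C#C[C@@H](C)CCC/C(C)=C/CC/C(C)=C/CCc1ccoc1
F9 | step 12 | 2-[(2S,6E,10E)-1-chloro-13-(furan-3-yl)-2,6,10-trimethyltrideca-6,10-dien-1-yl]-4,4,5,5-tetramethyl-1,3,2-dioxaborolane | CC1(C)OB(OC1(C)C)C(Cl)[C@@H](C)CCC/C(C)=C/CC/C(C)=C/CCc1ccoc1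
F10 | step 12 | (2S,6E,10E)-13-(furan-3-yl)-2,6,10-trimethyltrideca-6,10-dienal | O=C[C@@H](C)CCC/C(C)=C/CC/C(C)=C/CCc1ccoc1
F11 | step 12 | 3-[(3E,7E,12S)-14,14-dibromo-4,8,12-trimethyltetradeca-3,7,13-trien-1-yl]furan | BrC(Br)=C[C@@H](C)CCC/C(C)=C/CC/C(C)=C/CCc1ccoc1
F12 | step 8 | (2E,6E)-10-chloro-3,7-dimethyldeca-2,6-dien-1-ol | ClCCC/C(C)=C/CC/C(C)=C/CO
F13 | step 8 | (2E,6E)-1,10-dichloro-3,7-dimethyldeca-2,6-diene | ClCCC/C(C)=C/CC/C(C)=C/CCl
F14 | step 9 | chloro[(4E,8E)-11-(furan-3-yl)-4,8-dimethylundeca-4,8-dien-1-yl]magnesium | Cl[Mg]CCC/C(C)=C/CC/C(C)=C/CCc1ccoc1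
A1 | alternative 1 | (5E)-5-[(2S,6E,10E)-13-(furan-3-yl)-2,6,10-trimethyltrideca-6,10-dien-1-ylidene]-4-hydroxy-3-methylfuran-2(5H)-one | OC1=C(C)C(=O)O/C1=C/[C@@H](C)CCC/C(C)=C/CC/C(C)=C/CCc1ccoc1
A2 | alternative 1 | 2-(trimethylsilyl)ethyl (4E,6S,10E,14E)-17-(furan-3-yl)-4-iodo-2,6,10,14-tetramethyl-3-oxoheptadeca-4,10,14-trienoate | C[Si](C)(C)CCOC(=O)C(C)C(=O)/C(I)=C\[C@@H](C)CCC/C(C)=C/CC/C(C)=C/CCc1ccoc1
A3 | alternative 2 | (5E)-5-[(2S,6E,10E)-13-(furan-3-yl)-2,6,10-trimethyltrideca-6,10-dien-1-ylidene]-3-methyl-4-[2-(trimethylsilyl)ethoxy]furan-2(5H)-one | C[Si](C)(C)CCOC1=C(C)C(=O)O/C1=C/[C@@H](C)CCC/C(C)=C/CC/C(C)=C/CCc1ccoc1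
A4 | alternative 2 | (5E)-5-(iodomethylidene)-3-methyl-4-[2-(trimethylsilyl)ethoxy]furan-2(5H)-one | C[Si](C)(C)CCOC1=C(C)C(=O)O/C1=C/I
A5 | alternative 2 | 3-[(3E,7E,12S)-12-iodo-4,8-dimethyltrideca-3,7-dien-1-yl]furan | I[C@@H](C)CCC/C(C)=C/CC/C(C)=C/CCc1ccoc1
A6 | alternative 2 | [(2S,6E,10E)-13-(furan-3-yl)-6,10-dimethyltrideca-6,10-dien-2-yl][(trimethylsilyl)methyl]zinc | C[Si](C)(C)C[Zn][C@@H](C)CCC/C(C)=C/CC/C(C)=C/CCc1ccoc1
A7 | alternative 3 | (2S,6E,10E)-13-(furan-3-yl)-2,6,10-trimethyltrideca-6,10-dienal | O=C[C@@H](C)CCC/C(C)=C/CC/C(C)=C/CCc1ccoc1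
A8 | alternative 3 | (2E,6E,10E)-13-(furan-3-yl)-2,6,10-trimethyltrideca-2,6,10-trienal | O=C/C(C)=C/CC/C(C)=C/CC/C(C)=C/CCc1ccoc1
A9 | alternative 3 | 3-[(3E,7E)-4,8,12-trimethyltrideca-3,7,11-trien-1-yl]furan | CC(C)=CCC/C(C)=C/CC/C(C)=C/CCc1ccoc1
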